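**Assumption:** atom labels are the isochromene positions of the target (C1, O2, C3, C4, C4a, C5–C8, C8a) and primed labels C1′–C7′ for the heptenyl chain; the target is (7S,8S,8aS,1′E,3′S,4′R,5′R). Dimethyl (S)-malate and D-isoleucine are taken as commercial chiral starting materials. No step has been run; conditions are proposals.

## Retrosynthetic overview

1. Target 25 ⇐ intramolecular aldol condensation (C4a=C5, carbocycle formed last) of dihydropyranone 23 ⇐ 6-endo oxa-Michael closure (O2–C3, pyran ring formed first) of the unmasked β-hydroxy ynone from 21.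
2. Ynone 21 ⇐ C8a–C4a bond by nickel-electrocatalytic decarboxylative acylation of dioxane acid 10 (as its N-hydroxyphthalimide ester) with alkynoic thioester 19; the planar C8a radical couples trans to the C8 substituent.
3. Acid 10 ⇐ dimethyl (S)-malate 1 (C8 bought): formaldehyde aldol (C1), Weinreb amide, (1-ethoxyvinyl)lithium (C5, C6), chelation-controlled MeMgBr (C7).
4. Thioester 19 ⇐ D-isoleucine 11 (C4′, C5′ bought): hydroxy acid, Weinreb amide, silyl diynide, chelation-controlled MeMgBr (C3′), trans-hydroalumination, CO2.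

## Route

Step 1
Reactants: 1 dimethyl (S)-malate
Product: 4 (3R,4S)-4-hydroxy-5-oxooxolane-3-carboxylic acid, via open-chain aldol adduct 2 (not isolated), via lactone methyl ester 3 (not isolated)
Conditions: LiN(i-Pr)2 (2.3 equiv), THF, −78 → −20 °C; CH2O (gas), −78 °C; then 2 M HCl, 50 °C
Reagents that add atoms: formaldehyde C=O; water O
Why: Fráter–Seebach aldol of the chelated alkoxide–enolate dianion adds formaldehyde anti to the C8 oxygen (this C8a configuration is reset in step 13), the new alkoxide lactonises onto the α-hydroxy ester and acid hydrolysis frees the other carboxyl, so the two carboxyls are differentiated without protecting groups.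

Step 2
Reactants: 4 (3R,4S)-4-hydroxy-5-oxooxolane-3-carboxylic acid
Product: 5 (2R,3S)-3-hydroxy-2-(hydroxymethyl)-4-[methoxy(methyl)amino]-4-oxobutanoic acid
Conditions: MeNH(OMe)·HCl (3 equiv), i-PrMgCl (8 equiv), THF, −20 → 0 °C; 1 M HCl to pH 3
Reagents that add atoms: N,O-dimethylhydroxylamine hydrochloride CNOC.Cl
Why: Weinreb aminolysis of a lactone by the chloromagnesium amide opens the α-hydroxy lactone carbonyl (C7) while the magnesium carboxylate is inert; no stereocentre is touched.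

Step 3
Reactants: 5 (2R,3S)-3-hydroxy-2-(hydroxymethyl)-4-[methoxy(methyl)amino]-4-oxobutanoic acid
Product: 6 (4S,5R)-4-[methoxy(methyl)carbamoyl]-2,2-dimethyl-1,3-dioxane-5-carboxylic acid
Conditions: 2-methoxypropene (2.5 equiv), PPTS (5 mol%), DMF, 0 → 23 °C
Reagents that add atoms: 2-methoxypropene COC(C)=C
Why: Acetalisation of the 1,3-diol (O8, O1) as an isopropylidene acetal stops relactonisation and provides both the chelating C8 oxygen for step 5 and the six-membered ring that controls C8a in step 13.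

Step 4
Reactants: 6 (4S,5R)-4-[methoxy(methyl)carbamoyl]-2,2-dimethyl-1,3-dioxane-5-carboxylic acid, 7 ethyl vinyl ether
Product: 8 (4S,5R)-4-(2-ethoxyprop-2-enoyl)-2,2-dimethyl-1,3-dioxane-5-carboxylic acid
Conditions: 7, t-BuLi, THF, −78 → 0 °C; then 6, −78 °C; aq. NH4Cl, pH 4
Reagents that add atoms: none
Why: Acylation of (1-ethoxyvinyl)lithium by the Weinreb amide stops at the ketone through the stable chelated adduct, and the lithium carboxylate does not react at −78 °C.

Step 5
Reactants: 8 (4S,5R)-4-(2-ethoxyprop-2-enoyl)-2,2-dimethyl-1,3-dioxane-5-carboxylic acid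
Product: 10 (4S,5R)-4-[(2S)-3-ethoxy-2-(triethylsilyloxy)but-3-en-2-yl]-2,2-dimethyl-1,3-dioxane-5-carboxylic acid, via tertiary alcohol acid 9 (not isolated)
Conditions: MeMgBr (3.5 equiv), CH2Cl2/Et2O, −78 °C; then Et3SiOTf (3 equiv), 2,6-lutidine (0.5 equiv), −78 → 0 °C; pH 5 buffer
Reagents that add atoms: methylmagnesium bromide C[Mg]Br; triethylsilyl trifluoromethanesulfonate CC[Si](CC)(CC)OS(=O)(=O)C(F)(F)F
Why: Cram-chelate-controlled Grignard addition (magnesium bridges the ketone oxygen and the C8 acetal oxygen, methyl enters anti to C8a) sets C7 as S with the 7,8-oxygens in the cis-diol relationship, and silylating the tertiary alkoxide in the same flask prevents γ-lactonisation when the acid is activated in step 13.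

Step 6
Reactants: 11 D-isoleucine
Product: 12 (2R,3R)-2-hydroxy-3-methylpentanoic acid
Conditions: NaNO2 (1.5 equiv), 1 M H2SO4, 0 → 23 °C
Reagents that add atoms: water O
Why: Diazotisation of the α-amino acid proceeds with net retention (double inversion through the α-lactone), so C4′ and C5′ are taken unchanged from D-isoleucine.

Step 7
Reactants: 12 (2R,3R)-2-hydroxy-3-methylpentanoic acid
Product: 13 (2R,3R)-2-hydroxy-N-methoxy-N,3-dimethylpentanamide
Conditions: MeNH(OMe)·HCl, EDC·HCl, HOBt (cat.), N-methylmorpholine, CH2Cl2, 0 → 23 °C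
Reagents that add atoms: N,O-dimethylhydroxylamine hydrochloride CNOC.Cl
Why: Carbodiimide amide coupling works on the unprotected α-hydroxy acid and leaves both stereocentres untouched.

Step 8
Reactants: 13 (2R,3R)-2-hydroxy-N-methoxy-N,3-dimethylpentanamide, 14 1,4-bis(trimethylsilyl)buta-1,3-diyne
Product: 15 (6R,7R)-6-hydroxy-7-methyl-1-(trimethylsilyl)nona-1,3-diyn-5-one
Conditions: 14, MeLi·LiBr, THF, −78 → 23 °C; then 13 (0.4 equiv relative to diynide), −78 → −40 °C; aq. NH4Cl
Reagents that add atoms: none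
Why: Monodesilylation of the bis-silyl diyne by MeLi gives the lithium diynide, which is acylated once by the Weinreb amide (one further equivalent deprotonates the hydroxyl).

Step 9
Reactants: 15 (6R,7R)-6-hydroxy-7-methyl-1-(trimethylsilyl)nona-1,3-diyn-5-one
Product: 16 (5S,6R,7R)-5,7-dimethyl-1-(trimethylsilyl)nona-1,3-diyne-5,6-diol
Conditions: MeMgBr (3.5 equiv), THF, −78 °C; aq. NH4Cl
Reagents that add atoms: methylmagnesium bromide C[Mg]Br
Why: Chelation-controlled Grignard 1,2-addition to the α-hydroxy ketone through its magnesium alkoxide delivers methyl anti to the sec-butyl group and sets C3′ as S.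

Step 10
Reactants: 16 (5S,6R,7R)-5,7-dimethyl-1-(trimethylsilyl)nona-1,3-diyne-5,6-diol
Product: 17 (3E,5S,6R,7R)-5,7-dimethyl-1-(trimethylsilyl)non-3-en-1-yne-5,6-diol
Conditions: NaAlH2(OCH2CH2OMe)2 (4 equiv), THF, 0 → 23 °C; aq. NaOH
Reagents that add atoms: none
Why: Hydroxyl-directed trans-hydroalumination of a propargylic alcohol reduces only the alkyne next to the carbinol and gives the E alkene (C1′=C2′).

Step 11
Reactants: 17 (3E,5S,6R,7R)-5,7-dimethyl-1-(trimethylsilyl)non-3-en-1-yne-5,6-diol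
Product: 18 (4E,6S,7R,8R)-6,7-dihydroxy-6,8-dimethyldec-4-en-2-ynoic acid
Conditions: CsF (2 equiv), CO2 (1 atm), DMSO, 23 °C; then 0.5 M HCl to pH 3
Reagents that add atoms: carbon dioxide O=C=O
Why: Fluoride-promoted desilylative carboxylation of the alkynylsilane introduces the future C4a as a carboxyl without touching the diol.

Step 12
Reactants: 18 (4E,6S,7R,8R)-6,7-dihydroxy-6,8-dimethyldec-4-en-2-ynoic acid
Product: 19 S-pyridin-2-yl (4E,6S,7R,8R)-6,7-dihydroxy-6,8-dimethyldec-4-en-2-ynethioate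
Conditions: 2,2′-dipyridyl disulfide (1.2 equiv), PPh3 (1.2 equiv, premixed), MeCN, 0 °C
Reagents that add atoms: 2,2′-dipyridyl disulfide c1ccc(nc1)SSc1ccccn1
Why: Mukaiyama–Corey redox condensation gives the S-2-pyridyl thioester, and the rigid E-enyne spacer keeps the free hydroxyls from lactonising.

Step 13
Reactants: 10 (4S,5R)-4-[(2S)-3-ethoxy-2-(triethylsilyloxy)but-3-en-2-yl]-2,2-dimethyl-1,3-dioxane-5-carboxylic acid, 19 S-pyridin-2-yl (4E,6S,7R,8R)-6,7-dihydroxy-6,8-dimethyldec-4-en-2-ynethioate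
Product: 21 (4E,6S,7R,8R)-1-{(4S,5S)-4-[(2S)-3-ethoxy-2-(triethylsilyloxy)but-3-en-2-yl]-2,2-dimethyl-1,3-dioxan-5-yl}-6,7-dihydroxy-6,8-dimethyldec-4-en-2-yn-1-one, via N-hydroxyphthalimide ester 20 (not isolated)
Conditions: N-hydroxyphthalimide, i-PrN=C=N-i-Pr, DMAP (cat.), CH2Cl2, 23 °C; then 19 (1.5 equiv), NiBr2(MeOCH2CH2OMe) (20 mol%), 4,4′-di-tert-butyl-2,2′-bipyridine (24 mol%), LiBr, DMA, undivided cell, Zn anode, carbon cathode, constant current (2.5 F/mol), 23 °C
Reagents that add atoms: none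
Why: Proposed new method: nickel-electrocatalytic decarboxylative acylation that forms an ynone and the C8a–C4a bond; the closest known reactions are the Ni-catalysed reductive coupling of N-hydroxyphthalimide esters with S-2-pyridyl thioesters (zinc powder as reductant) and Ni-electrocatalytic decarboxylative alkenylation of such esters, and what is not yet shown is an alkynoyl thioester partner, electrochemical turnover for the acylation, and diastereocontrol on a 1,3-dioxane; cathodically formed zerovalent nickel inserts into the C(acyl)–S bond of 19, single-electron reduction of 20 releases CO2 and phthalimide anion to give the planar secondary dioxan-5-yl radical, which is captured by the acyl–nickel species and reductive elimination from trivalent nickel gives the ketone, so the C8a configuration from step 1 is erased and the bond forms anti to the bulky C4 substituent (trans-4,5-dioxane, the target's 8aS, also the thermodynamic epimer α to the ketone).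

Step 14
Reactants: 21 the trans ynone from step 13
Product: 23 (3S)-3-[(1S,2S)-1,2-dihydroxy-2-methyl-3-oxobutyl]-6-[(1E,3S,4R,5R)-3,4-dihydroxy-3,5-dimethylhept-1-en-1-yl]-2,3-dihydro-4H-pyran-4-one, via deprotected hydroxy ynone 22 (not isolated)
Conditions: TsOH·H2O (0.3 equiv), THF/H2O (4:1), 0 → 23 °C
Reagents that add atoms: water O
Why: Acid hydrolysis of the enol ether (to the C6 methyl ketone), the silyl ether and the acetonide is followed by acid-catalysed 6-endo-dig oxa-Michael cyclisation of the β-hydroxy ynone, which closes the pyran ring (O2–C3) as a 2,3-dihydro-4H-pyran-4-one.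

Step 15
Reactants: 23 the dihydropyranone from step 14
Product: 25 (7S,8S,8aS)-3-[(1E,3S,4R,5R)-3,4-dihydroxy-3,5-dimethylhept-1-en-1-yl]-7,8-dihydroxy-7-methyl-8,8a-dihydro-1H-isochromen-6(7H)-one, via aldol adduct 24 (not isolated)
Conditions: MgBr2·OEt2 (2 equiv), Et3N (3 equiv), THF, 0 → 23 °C; aq. NH4Cl
Reagents that add atoms: none
Why: Intramolecular aldol condensation under soft enolisation (the magnesium chelate of the α-ketol makes C5–H the most acidic site) adds C5 to the vinylogous-ester carbonyl C4a and loss of water gives the conjugated dienone, closing the carbocycle; C7, C8 and C8a are carried through, and C8a, now γ to the dienone, can only equilibrate towards the trans arrangement already present.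

## Compound list

1 | dimethyl (S)-malate | COC(=O)C[C@H](O)C(=O)OC | starting material
2 | dimethyl (2S,3R)-2-hydroxy-3-(hydroxymethyl)butanedioate (major anti adduct) | COC(=O)[C@@H](O)[C@@H](CO)C(=O)OC | intermediate
3 | methyl (3R,4S)-4-hydroxy-5-oxooxolane-3-carboxylate | O=C1OC[C@@H](C(=O)OC)[C@@H]1O | intermediate
4 | (3R,4S)-4-hydroxy-5-oxooxolane-3-carboxylic acid | O=C1OC[C@@H](C(=O)O)[C@@H]1O | intermediate
5 | (2R,3S)-3-hydroxy-2-(hydroxymethyl)-4-[methoxy(methyl)amino]-4-oxobutanoic acid | CON(C)C(=O)[C@@H](O)[C@@H](CO)C(=O)O | intermediate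
6 | (4S,5R)-4-[methoxy(methyl)carbamoyl]-2,2-dimethyl-1,3-dioxane-5-carboxylic acid (cis) | CON(C)C(=O)[C@H]1OC(C)(C)OC[C@H]1C(=O)O | intermediate
7 | ethyl vinyl ether | C=COCC | starting material
8 | (4S,5R)-4-(2-ethoxyprop-2-enoyl)-2,2-dimethyl-1,3-dioxane-5-carboxylic acid | CCOC(=C)C(=O)[C@H]1OC(C)(C)OC[C@H]1C(=O)O | intermediate
9 | (4S,5R)-4-[(2S)-3-ethoxy-2-hydroxybut-3-en-2-yl]-2,2-dimethyl-1,3-dioxane-5-carboxylic acid | CCOC(=C)[C@@](C)(O)[C@H]1OC(C)(C)OC[C@H]1C(=O)O | intermediate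
10 | (4S,5R)-4-[(2S)-3-ethoxy-2-(triethylsilyloxy)but-3-en-2-yl]-2,2-dimethyl-1,3-dioxane-5-carboxylic acid | CCOC(=C)[C@@](C)(O[Si](CC)(CC)CC)[C@H]1OC(C)(C)OC[C@H]1C(=O)O | intermediate
11 | D-isoleucine, (2R,3R)-2-amino-3-methylpentanoic acid | CC[C@@H](C)[C@@H](N)C(=O)O | starting material
12 | (2R,3R)-2-hydroxy-3-methylpentanoic acid | CC[C@@H](C)[C@@H](O)C(=O)O | intermediate
13 | (2R,3R)-2-hydroxy-N-methoxy-N,3-dimethylpentanamide | CC[C@@H](C)[C@@H](O)C(=O)N(C)OC | intermediate
14 | 1,4-bis(trimethylsilyl)buta-1,3-diyne | C[Si](C)(C)C#CC#C[Si](C)(C)C | starting material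
15 | (6R,7R)-6-hydroxy-7-methyl-1-(trimethylsilyl)nona-1,3-diyn-5-one | CC[C@@H](C)[C@@H](O)C(=O)C#CC#C[Si](C)(C)C | intermediate
16 | (5S,6R,7R)-5,7-dimethyl-1-(trimethylsilyl)nona-1,3-diyne-5,6-diol | CC[C@@H](C)[C@@H](O)[C@@](C)(O)C#CC#C[Si](C)(C)C | intermediate
17 | (3E,5S,6R,7R)-5,7-dimethyl-1-(trimethylsilyl)non-3-en-1-yne-5,6-diol | CC[C@@H](C)[C@@H](O)[C@@](C)(O)/C=C/C#C[Si](C)(C)C | intermediate
18 | (4E,6S,7R,8R)-6,7-dihydroxy-6,8-dimethyldec-4-en-2-ynoic acid | CC[C@@H](C)[C@@H](O)[C@@](C)(O)/C=C/C#CC(=O)O | intermediate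
19 | S-pyridin-2-yl (4E,6S,7R,8R)-6,7-dihydroxy-6,8-dimethyldec-4-en-2-ynethioate | CC[C@@H](C)[C@@H](O)[C@@](C)(O)/C=C/C#CC(=O)Sc1ccccn1 | intermediate
20 | 1,3-dioxoisoindolin-2-yl (4S,5R)-4-[(2S)-3-ethoxy-2-(triethylsilyloxy)but-3-en-2-yl]-2,2-dimethyl-1,3-dioxane-5-carboxylate | CCOC(=C)[C@@](C)(O[Si](CC)(CC)CC)[C@H]1OC(C)(C)OC[C@H]1C(=O)ON1C(=O)c2ccccc2C1=O | intermediate
21 | (4E,6S,7R,8R)-1-{(4S,5S)-4-[(2S)-3-ethoxy-2-(triethylsilyloxy)but-3-en-2-yl]-2,2-dimethyl-1,3-dioxan-5-yl}-6,7-dihydroxy-6,8-dimethyldec-4-en-2-yn-1-one (trans dioxane) | CCOC(=C)[C@@](C)(O[Si](CC)(CC)CC)[C@H]1OC(C)(C)OC[C@@H]1C(=O)C#C/C=C/[C@](C)(O)[C@H](O)[C@H](C)CC | intermediate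
22 | (3S,4S,5S,9E,11S,12R,13R)-3,4,11,12-tetrahydroxy-5-(hydroxymethyl)-3,11,13-trimethylpentadec-9-en-7-yne-2,6-dione | CC(=O)[C@@](C)(O)[C@@H](O)[C@H](CO)C(=O)C#C/C=C/[C@](C)(O)[C@H](O)[C@H](C)CC | intermediate
23 | (3S)-3-[(1S,2S)-1,2-dihydroxy-2-methyl-3-oxobutyl]-6-[(1E,3S,4R,5R)-3,4-dihydroxy-3,5-dimethylhept-1-en-1-yl]-2,3-dihydro-4H-pyran-4-one | CC(=O)[C@@](C)(O)[C@@H](O)[C@@H]1COC(/C=C/[C@](C)(O)[C@H](O)[C@H](C)CC)=CC1=O | intermediate
24 | 4a-hydroxy-4a,5-dihydro derivative of 25 (aldol adduct, both C4a epimers) | CC[C@@H](C)[C@@H](O)[C@@](C)(O)/C=C/C1=CC2(O)CC(=O)[C@@](C)(O)[C@@H](O)[C@@H]2CO1 | intermediate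
25 | (7S,8S,8aS)-3-[(1E,3S,4R,5R)-3,4-dihydroxy-3,5-dimethylhept-1-en-1-yl]-7,8-dihydroxy-7-methyl-8,8a-dihydro-1H-isochromen-6(7H)-one | CC[C@@H](C)[C@@H](O)[C@@](C)(O)/C=C/C1=CC2=CC(=O)[C@@](C)(O)[C@@H](O)[C@@H]2CO1 | target

## Step count

Total step count: 15.
Longest linear sequence: 10 steps (steps 6–12, then 13, 14, 15); the malate branch is 5 steps before the union.

## Three steps most likely to fail

**Step 13 (the proposed new coupling).** The alkynoyl thioester may suffer radical conjugate addition or bind nickel through the alkyne, and the trans selectivity is a prediction. The fallback uses only known ionic chemistry and sets out from acid 10 and silyl enyne 17. Acid 10 is coupled with MeNH(OMe)·HCl (EDC·HCl, HOBt) to the Weinreb amide (4S,5R)-4-[(2S)-3-ethoxy-2-(triethylsilyloxy)but-3-en-2-yl]-N-methoxy-N,2,2-trimethyl-1,3-dioxane-5-carboxamide F1. Enyne 17 is desilylated with K2CO3 in MeOH to (3E,5S,6R,7R)-5,7-dimethylnon-3-en-1-yne-5,6-diol F2. The trilithio derivative of F2 (n-BuLi, 3 equiv, THF, −78 °C) is acylated by F1 to give the cis ynone, the (4S,5R) C8a epimer of 21, F3. Brief treatment with Et3N in CH2Cl2 equilibrates the centre α to the ynone to the trans-diequatorial isomer, and the route is rejoined at 21.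

**Step 15 (aldol condensation onto the vinylogous-ester carbonyl).** The pyranone carbonyl is a weak electrophile and the C8 hydroxyl is β to it, so dehydration or retro-oxa-Michael opening can compete. The fallback closes the carbocycle before the pyran and sets out from ynone 21. PPTS in wet acetone at 0 °C hydrolyses only the enol ether to the methyl ketone (4E,6S,7R,8R)-1-{(4S,5S)-2,2-dimethyl-4-[(2S)-3-oxo-2-(triethylsilyloxy)butan-2-yl]-1,3-dioxan-5-yl}-6,7-dihydroxy-6,8-dimethyldec-4-en-2-yn-1-one F4. Anhydrous TsOH in benzene at 40 °C effects acid-catalysed aldol condensation onto the ynone carbonyl to give the protected 3-alkynylcyclohexenone (4aS,8S,8aS)-5-[(3E,5S,6R,7R)-5,6-dihydroxy-5,7-dimethylnon-3-en-1-yn-1-yl]-2,2,8-trimethyl-8-(triethylsilyloxy)-4a,8a-dihydro-4H-1,3-benzodioxin-7(8H)-one F5. Aqueous HCl in THF removes acetonide and silyl ether, and AgOTf (5 mol%) closes the pyran by 6-endo-dig 1,6-oxa-Michael addition of the C1 hydroxyl, rejoining the route at 25.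

**Step 1 (formaldehyde aldol of the malate dianion).** Gaseous formaldehyde can over-react, and the β-hydroxy ester can undergo retro-aldol cleavage or dehydration during hydrolysis. The fallback sets out from 1 and uses the classical Fráter–Seebach alkylation with benzyl chloromethyl ether (LiN(i-Pr)2, THF, −78 → −20 °C) to give dimethyl (2S,3R)-3-[(benzyloxy)methyl]-2-hydroxybutanedioate F6. Hydrogenolysis (H2, Pd/C, MeOH) frees the primary alcohol, which is compound 2 and lactonises to 3; the acid hydrolysis of step 1 then gives 4.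

## Further compounds

F1 | step 13 | (4S,5R)-4-[(2S)-3-ethoxy-2-(triethylsilyloxy)but-3-en-2-yl]-N-methoxy-N,2,2-trimethyl-1,3-dioxane-5-carboxamide | CCOC(=C)[C@@](C)(O[Si](CC)(CC)CC)[C@H]1OC(C)(C)OC[C@H]1C(=O)N(C)OC
F2 | step 13 | (3E,5S,6R,7R)-5,7-dimethylnon-3-en-1-yne-5,6-diol | CC[C@@H](C)[C@@H](O)[C@@](C)(O)/C=C/C#C
F3 | step 13 | (4E,6S,7R,8R)-1-{(4S,5R)-4-[(2S)-3-ethoxy-2-(triethylsilyloxy)but-3-en-2-yl]-2,2-dimethyl-1,3-dioxan-5-yl}-6,7-dihydroxy-6,8-dimethyldec-4-en-2-yn-1-one (cis dioxane) | CCOC(=C)[C@@](C)(O[Si](CC)(CC)CC)[C@H]1OC(C)(C)OC[C@H]1C(=O)C#C/C=C/[C@](C)(O)[C@H](O)[C@H](C)CC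
F4 | step 15 | (4E,6S,7R,8R)-1-{(4S,5S)-2,2-dimethyl-4-[(2S)-3-oxo-2-(triethylsilyloxy)butan-2-yl]-1,3-dioxan-5-yl}-6,7-dihydroxy-6,8-dimethyldec-4-en-2-yn-1-one | CC(=O)[C@@](C)(O[Si](CC)(CC)CC)[C@H]1OC(C)(C)OC[C@@H]1C(=O)C#C/C=C/[C@](C)(O)[C@H](O)[C@H](C)CC
F5 | step 15 | (4aS,8S,8aS)-5-[(3E,5S,6R,7R)-5,6-dihydroxy-5,7-dimethylnon-3-en-1-yn-1-yl]-2,2,8-trimethyl-8-(triethylsilyloxy)-4a,8a-dihydro-4H-1,3-benzodioxin-7(8H)-one | O=C1C=C(C#C/C=C/[C@](C)(O)[C@H](O)[C@H](C)CC)[C@H]2COC(C)(C)O[C@@H]2[C@]1(C)O[Si](CC)(CC)CC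
F6 | step 1 | dimethyl (2S,3R)-3-[(benzyloxy)methyl]-2-hydroxybutanedioate | COC(=O)[C@@H](O)[C@@H](COCc1ccccc1)C(=O)OC
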